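**Retrosynthetic overview**
1. Target 5 ⇒ 1,3-diketone 4 by opening ring C at the O1–C8a aryl ether bond; forward, a dehydrogenative aryl C–H / enol O–H closure is the last step.
2. Diketone 4 ⇒ methyl ketone 2 + aryl ester 3 (crossed Claisen condensation, forms the C2–C3 bond of the future pyranone).
3. Ketone 2 ⇒ 1,2,4-trimethoxybenzene 1 + acetic anhydride (Friedel–Crafts acylation).
4. Ring order: rings A and B are bought as arenes; ring C (the pyranone) is the only ring made, in the final step.

Assumption: the target has no stereocentre and is achiral, so no stereocontrol is needed; ester 3 is taken as a catalogue compound.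

**Step 1**
Reactants: 1 1,2,4-trimethoxybenzene
Product: 2 1-(2,4,5-trimethoxyphenyl)ethan-1-one
Conditions: Ac2O (1.5 equiv), Sc(OTf)3 (5 mol %), MeNO2, 50 °C
Reagents that add atoms: acetic anhydride CC(=O)OC(C)=O
Why: Friedel–Crafts acylation at C5 of 1 (para to the 2-OMe, ortho to the 4-OMe, the most activated unhindered position) gives only the 2,4,5-pattern; the mild catalytic Lewis acid does not cleave the methyl ethers and the ketone product is deactivated toward a second acylation.

**Step 2**
Reactants: 2 1-(2,4,5-trimethoxyphenyl)ethan-1-one, 3 methyl 2,3,4-trimethoxybenzoate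
Product: 4 1-(2,4,5-trimethoxyphenyl)-3-(2,3,4-trimethoxyphenyl)propane-1,3-dione
Conditions: NaH (2.5 equiv), THF, reflux; then 1 M HCl, 0 °C
Reagents that add atoms: none
Why: Crossed Claisen condensation of a methyl ketone enolate with a non-enolisable aryl ester; only one C–C connectivity is possible and deprotonation of the acidic 1,3-diketone by the excess base makes the condensation irreversible.

**Step 3**
Reactants: 4 1-(2,4,5-trimethoxyphenyl)-3-(2,3,4-trimethoxyphenyl)propane-1,3-dione
Product: 5 5,7,8-trimethoxy-2-(2,3,4-trimethoxyphenyl)-4H-chromen-4-one (2',3',4',5,7,8-hexamethoxyflavone)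
Conditions: graphite anode, Pt cathode, undivided cell, constant current 2 mA cm−2, 2.2 F mol−1, n-Bu4NPF6 (0.1 M), HFIP/CH2Cl2 4:1 (5 mM in 4), rt, Ar
Reagents that add atoms: none
Why: Proposed new method: anodic dehydrogenative aryl C–H / enol O–H coupling; one-electron oxidation of 4 in HFIP places the hole on ring A (a 1,2,4-trimethoxybenzene unit, roughly 0.3 V easier to oxidise than the 1,2,3-trimethoxy ring B), the enol oxygen next to ring B adds to C6 of that radical cation through a six-membered transition state (the only ring A C–H it can reach, ortho to the 5-OMe; the central carbon could only close a four-membered ring), and proton loss, a second one-electron oxidation and loss of the ring proton aromatise to the chromone while the cathode turns the released protons into H2; the closest known reaction types are the anodic or photoredox dehydrogenative lactonisation of biaryl-2-carboxylic acids to benzocoumarins and the oxidative enol-to-arene C–O cyclisation of 2-aryl-1,3-dicarbonyl compounds to benzofurans, and to my knowledge neither has been shown for 1,3-diaryl-1,3-diketones closing to flavones; no stereocentre is formed.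

**Compound list**
1 | 1,2,4-trimethoxybenzene | COc1ccc(OC)c(OC)c1 | starting material
2 | 1-(2,4,5-trimethoxyphenyl)ethan-1-one | CC(=O)c1cc(OC)c(OC)cc1OC | intermediate
3 | methyl 2,3,4-trimethoxybenzoate | COC(=O)c1ccc(OC)c(OC)c1OC | starting material
4 | 1-(2,4,5-trimethoxyphenyl)-3-(2,3,4-trimethoxyphenyl)propane-1,3-dione | COc1cc(OC)c(OC)cc1C(=O)CC(=O)c1ccc(OC)c(OC)c1OC | intermediate
5 | 5,7,8-trimethoxy-2-(2,3,4-trimethoxyphenyl)-4H-chromen-4-one | COc1ccc(-c2cc(=O)c3c(OC)cc(OC)c(OC)c3o2)c(OC)c1OC | target

**Total step count:** 3
**Longest linear sequence:** 3 (1 → 2 → 4 → 5)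

**Steps most likely to fail**

Step 3 (the new electrochemical ring closure) is the main risk. Possible failures:
- closure onto ring B instead, giving the 5,6,7-trimethoxy-2-(2,4,5-trimethoxyphenyl) isomer;
- ipso attack at the 2-OMe carbon of ring A;
- over-oxidation of the para-dimethoxy product to a 5,8-quinone if water is present;
- intermolecular coupling at higher concentration.

The fallback uses only known chemistry; it sets out from ester 3 and comes back at target 5. Bought 1,2,3,5-tetramethoxybenzene F1 is acetylated with AcCl/AlCl3 (Et2O, 0 °C to rt). The AlCl3 chelate also cleaves the crowded methyl ether next to the new acetyl group, giving 1-(2-hydroxy-3,4,6-trimethoxyphenyl)ethan-1-one F2. The direction of this demethylation is recalled from the classical route to 5,7,8-trioxygenated flavones and should be confirmed on the first batch. Crossed Claisen condensation of F2 with 3 (NaH 3.5 equiv, THF, reflux; then HCl) gives 1-(2-hydroxy-3,4,6-trimethoxyphenyl)-3-(2,3,4-trimethoxyphenyl)propane-1,3-dione F3. Acid cyclodehydration (cat. H2SO4, AcOH, 100 °C) then closes ring C through the O1–C2 bond to 5.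

Step 2 (Claisen condensation) may stall because the ortho-methoxy, electron-rich ester 3 is a poor electrophile, and ketone 2 may self-condense. The fallback replaces ester acylation by aldol addition and oxidation; it sets out from ketone 2 and comes back at diketone 4. The lithium enolate of 2 (LiN(i-Pr)2, THF, −78 °C) adds to bought 2,3,4-trimethoxybenzaldehyde F4 to give racemic 3-hydroxy-1-(2,4,5-trimethoxyphenyl)-3-(2,3,4-trimethoxyphenyl)propan-1-one F5. Oxidation of F5 with IBX (EtOAc, 77 °C) gives 4.

Step 1 (catalytic Friedel–Crafts acylation) may stop short through product inhibition of the catalyst. The fallback replaces acylation by formylation, methyl addition and oxidation; it sets out from 1 and comes back at 2. Vilsmeier–Haack formylation of 1 (POCl3, DMF, 0 to 60 °C; aqueous NaOAc) gives 2,4,5-trimethoxybenzaldehyde F6. MeMgBr (THF, 0 °C) converts F6 into racemic 1-(2,4,5-trimethoxyphenyl)ethan-1-ol F7. MnO2 (CH2Cl2, rt) oxidises F7 to 2.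

**Further compounds**
F1 | step 3 | 1,2,3,5-tetramethoxybenzene | COc1cc(OC)c(OC)c(OC)c1
F2 | step 3 | 1-(2-hydroxy-3,4,6-trimethoxyphenyl)ethan-1-one | CC(=O)c1c(O)c(OC)c(OC)cc1OC
F3 | step 3 | 1-(2-hydroxy-3,4,6-trimethoxyphenyl)-3-(2,3,4-trimethoxyphenyl)propane-1,3-dione | COc1cc(OC)c(OC)c(O)c1C(=O)CC(=O)c1ccc(OC)c(OC)c1OC
F4 | step 2 | 2,3,4-trimethoxybenzaldehyde | O=Cc1ccc(OC)c(OC)c1OC
F5 | step 2 | 3-hydroxy-1-(2,4,5-trimethoxyphenyl)-3-(2,3,4-trimethoxyphenyl)propan-1-one (racemic) | COc1cc(OC)c(OC)cc1C(=O)CC(O)c1ccc(OC)c(OC)c1OC
F6 | step 1 | 2,4,5-trimethoxybenzaldehyde | O=Cc1cc(OC)c(OC)cc1OC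
F7 | step 1 | 1-(2,4,5-trimethoxyphenyl)ethan-1-ol (racemic) | CC(O)c1cc(OC)c(OC)cc1OC
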